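## Retrosynthetic overview

1. Target ⇐ phenol 16 (para-bromination last) ⇐ (Z)-bromoalkene, by removing the less hindered bromine of a dibromomethylidene group ⇐ cyclopentanone 13. Cyclopentane locants: C1 quaternary benzylic carbon, C2 CH(CH3), C3 the carbon that carries =CHBr, C4 and C5 the two CH2.
2. Enabling feature: C1 and the ring CH2 C5 are both β to C3. With C3 as a ketone they are the two termini of a cross-conjugated divinyl ketone, so the C1–C5 bond is made by a 4π-conrotatory Nazarov electrocyclization, which unites two carbons of like (electrophilic) polarity and creates the quaternary centre.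
3. Second feature: the phenol oxygen and the methyl carbon on C2 are 1,6-related through the arene and C1, so they are tied as the O–CH2 of a 2H-chromene. This temporary pyran ring fixes the geometry of the tetrasubstituted alkene and masks the phenol. It is later opened by retro-oxa-Michael elimination to a methylidene, whose hydrogenation sets the C2 methyl cis to the aryl group.
4. Ring order: benzene and pyran rings are bought together as 7-methylchroman-4-one; the cyclopentenone ring is closed in the Nazarov step; the pyran ring is then opened.
5. Dienone 8 ⇐ chromanone 1 by Vilsmeier–Haack chloroformylation, Suzuki–Miyaura methylation, (E)-silylvinyl addition and oxidation.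

Key step: step 5

Remarks (assumptions):
- 7-Methylchroman-4-one (1) and [(E)-2-bromoethenyl]trimethylsilane (5) are taken as purchasable; 1 is otherwise two steps from m-cresol and 3-chloropropanoic acid.
- The sense of induction of the chiral acid in step 5 cannot be predicted with certainty; which antipode leads to 10 is to be found by a test reaction.

## Route

Step 1
Reactants: 1 7-methylchroman-4-one
Product: 3 4-chloro-7-methyl-2H-chromene-3-carbaldehyde, via iminium chloride 2 (not isolated)
Conditions: POCl3, DMF, 0 → 60 °C; then ice/H2O
Reagents that add atoms: N,N-dimethylformamide, CN(C)C=O (formyl carbon); phosphoryl chloride, O=P(Cl)(Cl)Cl (chlorine); water, O (aldehyde oxygen)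
Why: Vilsmeier–Haack chloroformylation, in which the chloroiminium reagent formylates the enolizable C3 of the chromanone and the vinylogous amide oxygen is exchanged for chloride, is the standard conversion of chroman-4-ones into 4-chloro-2H-chromene-3-carbaldehydes; no stereocentre is formed.

Step 2
Reactants: 3 4-chloro-7-methyl-2H-chromene-3-carbaldehyde
Product: 4 4,7-dimethyl-2H-chromene-3-carbaldehyde
Conditions: MeB(OH)2, Pd(OAc)2 (cat.), SPhos (cat.), K3PO4, toluene/H2O, 90 °C
Reagents that add atoms: methylboronic acid, CB(O)O
Why: Suzuki–Miyaura coupling of a β-chlorovinyl aldehyde (a vinylogous acid chloride) should be easy because zerovalent palladium inserts readily into this activated C–Cl bond, and the ring fixes the position and geometry of the double bond.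

Step 3
Reactants: 4 4,7-dimethyl-2H-chromene-3-carbaldehyde; 5 [(E)-2-bromoethenyl]trimethylsilane
Product: 7 (2E)-1-(4,7-dimethyl-2H-chromen-3-yl)-3-(trimethylsilyl)prop-2-en-1-ol (racemic carbinol), via vinyllithium 6 (not isolated)
Conditions: 5, t-BuLi (2 equiv), Et2O, −78 °C; then 4, −78 → 0 °C; H2O
Reagents that add atoms: none
Why: bromine–lithium exchange with retention of alkene geometry gives the (E)-vinyllithium, which adds 1,2 to the enal; the carbinol centre is formed racemic and is removed by the oxidation that follows.

Step 4
Reactants: 7 (2E)-1-(4,7-dimethyl-2H-chromen-3-yl)-3-(trimethylsilyl)prop-2-en-1-ol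
Product: 8 (2E)-1-(4,7-dimethyl-2H-chromen-3-yl)-3-(trimethylsilyl)prop-2-en-1-one
Conditions: MnO2, CH2Cl2, rt
Reagents that add atoms: none
Why: MnO2 oxidation of a doubly allylic alcohol gives the cross-conjugated dienone under neutral conditions that leave the vinylsilane and the allylic aryl ether untouched.

Step 5
Reactants: 8 (2E)-1-(4,7-dimethyl-2H-chromen-3-yl)-3-(trimethylsilyl)prop-2-en-1-one
Product: 10 (3aS,9bR)-7,9b-dimethyl-3a,9b-dihydrocyclopenta[c]chromen-3(4H)-one, via cross-conjugated dienol 9 (not isolated)
Conditions: Zn(OTf)2 (5 mol%), 6,6'-bis(2,4,6-triisopropylphenyl)-SPINOL hydrogen phosphate (6 mol%; the antipode that gives (3aS,9bR)-10), PhOH (1.1 equiv), ClCH2CH2Cl, 40 °C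
Reagents that add atoms: none
Why: Proposed new method: a catalytic enantioselective silicon-directed Nazarov cyclization that closes onto a fully substituted, ring-locked β-carbon, in which Zn(OTf)2 on the ketone oxygen (the chromene ether oxygen can serve as a second contact in a six-membered chelate) generates the hydroxypentadienyl cation and a thermally allowed conrotatory 4π electrocyclization (cationic, formally 5-endo) closes the cyclopentenone ring between the benzylic chromene carbon and the silyl-bearing vinyl carbon; the closest known reaction types are the enantioselective silicon-directed Nazarov cyclization of β-silyl dienones under cooperative Zn(OTf)2/chiral spiro phosphoric acid catalysis and chiral-Brønsted-acid Nazarov closures that create quaternary carbons. The closing terminus is a benzylic cation stabilized by the ortho ring oxygen, and the α-substituent (the ring CH2) favours the reactive U-shaped conformer, so closure should be feasible despite the inward methyl group. The quaternary centre (9bR) is set by torquoselectivity: the chiral phosphate held at the zinc-bound oxygen makes the two senses of conrotation diastereomeric, and because the chromene ring fixes the alkene geometry (methyl inward, arene outward) each sense leads to one enantiomer only. Loss of the silyl group from the β-silyl-stabilized oxyallyl cation to phenol gives dienol 9 with the new C=C away from the quaternary carbon, and this fast desilylation is what should outrun a 1,2-aryl or 1,2-methyl shift from the new quaternary centre. Protonation of 9 at the ring-fusion carbon gives the cis-fused enone (3aS) for reasons of ring strain; this centre is of no consequence because step 6 removes it.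

Step 6
Reactants: 10 (3aS,9bR)-7,9b-dimethyl-3a,9b-dihydrocyclopenta[c]chromen-3(4H)-one
Product: 12 2-[(1S)-1-methyl-5-methylidene-4-oxocyclopent-2-en-1-yl]-5-methylphenyl acetate, via ring-opened phenol 11 (not isolated)
Conditions: DBU (2.5 equiv), Ac2O (1.3 equiv), MeCN, 0 °C → rt
Reagents that add atoms: acetic anhydride, CC(=O)OC(C)=O
Why: retro-oxa-Michael (E1cB) opening, the same process as the base-induced flavanone-to-chalcone opening, should work because the ring-fusion hydrogen is the only α-hydrogen of 10, the dienolate expels the β-aryloxide, and irreversible O-acetylation of phenoxide 11 drains any reversible oxa-Michael re-addition; the quaternary centre is untouched.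

Step 7
Reactants: 12 2-[(1S)-1-methyl-5-methylidene-4-oxocyclopent-2-en-1-yl]-5-methylphenyl acetate
Product: 13 2-[(1R,2R)-1,2-dimethyl-3-oxocyclopentyl]-5-methylphenyl acetate
Conditions: H2 (1 atm), Pd/C, EtOAc, rt
Reagents that add atoms: none
Why: heterogeneous hydrogenation of both C=C bonds under neutral conditions should add hydrogen to the exocyclic methylidene from the face opposite the bulky 2-acetoxyaryl group on the adjacent quaternary carbon, placing the new methyl cis to the aryl group (2R); the methylidene cannot migrate because its ring neighbours are a quaternary carbon and the carbonyl.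

Step 8
Reactants: 13 2-[(1R,2R)-1,2-dimethyl-3-oxocyclopentyl]-5-methylphenyl acetate
Product: 14 2-[(1R,2R)-3-(dibromomethylidene)-1,2-dimethylcyclopentyl]-5-methylphenyl acetate
Conditions: CBr4, PPh3, Zn dust, CH2Cl2, rt; then 13, reflux
Reagents that add atoms: carbon tetrabromide, BrC(Br)(Br)Br
Why: Ramirez gem-dibromoolefination with the non-basic ylide Ph3P=CBr2 (zinc removes the acidic Ph3PBr2) converts the ketone without enolizing the α-centre, which carries the less stable aryl-cis methyl and would epimerize under basic olefination conditions.

Step 9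
Reactants: 14 2-[(1R,2R)-3-(dibromomethylidene)-1,2-dimethylcyclopentyl]-5-methylphenyl acetate
Product: 15 2-[(1R,2R,3Z)-3-(bromomethylidene)-1,2-dimethylcyclopentyl]-5-methylphenyl acetate
Conditions: Bu3SnH (1.05 equiv), Pd(PPh3)4 (cat.), toluene, rt
Reagents that add atoms: none
Why: in this palladium-catalysed stereoselective hydrogenolysis of a 1,1-dibromoalkene, zerovalent palladium should insert into the less hindered C–Br bond (cis to the ring CH2, away from the methyl-bearing carbon flanked by the quaternary centre) and the tin hydride replaces it by hydrogen with retention, leaving the bromine cis to the methyl-bearing carbon (Z).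

Step 10
Reactants: 15 2-[(1R,2R,3Z)-3-(bromomethylidene)-1,2-dimethylcyclopentyl]-5-methylphenyl acetate
Product: 16 2-[(1R,2R,3Z)-3-(bromomethylidene)-1,2-dimethylcyclopentyl]-5-methylphenol
Conditions: K2CO3 (cat.), MeOH, 0 °C → rt
Reagents that add atoms: none
Why: mild transesterification removes the aryl acetate; the vinyl bromide and the now non-enolizable allylic stereocentre are inert to carbonate in methanol.

Step 11
Reactants: 16 2-[(1R,2R,3Z)-3-(bromomethylidene)-1,2-dimethylcyclopentyl]-5-methylphenol
Product: 17 4-bromo-2-[(1R,2R,3Z)-3-(bromomethylidene)-1,2-dimethylcyclopentyl]-5-methylphenol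
Conditions: NBS (1.0 equiv), MeCN, −20 → 0 °C
Reagents that add atoms: N-bromosuccinimide, O=C1CCC(=O)N1Br
Why: electrophilic aromatic bromination of the free phenol, which is far more nucleophilic than the electron-poor bromoalkene, should occur at the position para to OH (ortho to the aryl methyl), the only unhindered activated site.

## Compound list

1 | 7-methylchroman-4-one (7-methyl-2,3-dihydro-4H-chromen-4-one) | Cc1ccc2c(c1)OCCC2=O | starting material
2 | N-[(4-chloro-7-methyl-2H-chromen-3-yl)methylidene]-N-methylmethanaminium chloride | Cc1ccc2c(c1)OCC(C=[N+](C)C)=C2Cl.[Cl-] | intermediate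
3 | 4-chloro-7-methyl-2H-chromene-3-carbaldehyde | Cc1ccc2c(c1)OCC(C=O)=C2Cl | intermediate
4 | 4,7-dimethyl-2H-chromene-3-carbaldehyde | Cc1ccc2c(c1)OCC(C=O)=C2C | intermediate
5 | [(E)-2-bromoethenyl]trimethylsilane | C[Si](C)(C)/C=C/Br | starting material
6 | [(E)-2-(trimethylsilyl)ethenyl]lithium | C[Si](C)(C)/C=C/[Li] | intermediate
7 | (2E)-1-(4,7-dimethyl-2H-chromen-3-yl)-3-(trimethylsilyl)prop-2-en-1-ol, racemic at the carbinol carbon | Cc1ccc2c(c1)OCC(C(O)/C=C/[Si](C)(C)C)=C2C | intermediate
8 | (2E)-1-(4,7-dimethyl-2H-chromen-3-yl)-3-(trimethylsilyl)prop-2-en-1-one | Cc1ccc2c(c1)OCC(C(=O)/C=C/[Si](C)(C)C)=C2C | intermediate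
9 | (9bS)-7,9b-dimethyl-4,9b-dihydrocyclopenta[c]chromen-3-ol | OC1=C2COc3cc(C)ccc3[C@]2(C)C=C1 | intermediate
10 | (3aS,9bR)-7,9b-dimethyl-3a,9b-dihydrocyclopenta[c]chromen-3(4H)-one | O=C1C=C[C@@]2(C)c3ccc(C)cc3OC[C@@H]12 | intermediate
11 | (4S)-4-(2-hydroxy-4-methylphenyl)-4-methyl-5-methylidenecyclopent-2-en-1-one | Cc1cc(O)c(cc1)[C@]1(C)C=CC(=O)C1=C | intermediate
12 | 2-[(1S)-1-methyl-5-methylidene-4-oxocyclopent-2-en-1-yl]-5-methylphenyl acetate | CC(=O)Oc1cc(C)ccc1[C@]1(C)C=CC(=O)C1=C | intermediate
13 | 2-[(1R,2R)-1,2-dimethyl-3-oxocyclopentyl]-5-methylphenyl acetate | CC(=O)Oc1cc(C)ccc1[C@]1(C)CCC(=O)[C@@H]1C | intermediate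
14 | 2-[(1R,2R)-3-(dibromomethylidene)-1,2-dimethylcyclopentyl]-5-methylphenyl acetate | CC(=O)Oc1cc(C)ccc1[C@]1(C)CCC(=C(Br)Br)[C@@H]1C | intermediate
15 | 2-[(1R,2R,3Z)-3-(bromomethylidene)-1,2-dimethylcyclopentyl]-5-methylphenyl acetate | CC(=O)Oc1cc(C)ccc1[C@]1(C)CC/C(=C/Br)[C@@H]1C | intermediate
16 | 2-[(1R,2R,3Z)-3-(bromomethylidene)-1,2-dimethylcyclopentyl]-5-methylphenol | Cc1cc(O)c(cc1)[C@]1(C)CC/C(=C/Br)[C@@H]1C | intermediate
17 | 4-bromo-2-[(1R,2R,3Z)-3-(bromomethylidene)-1,2-dimethylcyclopentyl]-5-methylphenol | Cc1cc(O)c([C@]2(C)CC/C(=C/Br)[C@@H]2C)cc1Br | target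

Total step count: 11.
Longest linear sequence: 11 steps (1 → 17); 5 enters as a purchased reagent.

## Steps most likely to fail

1. Step 5 (proposed new method). The chiral acid pair may fail to impose one sense of conrotation (low torquoselectivity), or may not turn over on the hindered, fully substituted terminus. Fallback with known chemistry: setting out from dienone 8, stoichiometric FeCl3 in CH2Cl2 (−30 → 0 °C) should effect the established silicon-directed Nazarov cyclization to the racemic cis-fused enone F1 (10 together with its mirror image). Resolution of F1 by preparative chromatography on a chiral stationary phase comes back to the route at 10.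

2. Step 9. The oxidative addition may not discriminate enough between the two C–Br bonds, which would erode the Z geometry; the hindered ketone may also olefinate slowly in step 8. Fallback setting out from ketone 13:
 - Lombardo-type methylenation (Zn, CH2Br2, TiCl4, THF/CH2Cl2; non-basic, so no epimerization) should give 2-[(1R,2S)-1,2-dimethyl-3-methylidenecyclopentyl]-5-methylphenyl acetate F2 (same spatial arrangement as 13; the descriptor changes by priority only).
 - A boryl-Heck reaction (catecholchloroborane, zerovalent palladium catalyst with a bulky phosphine, Cy2NMe) should give the (E)-alkenyl catecholboronate F3 with boron on the unhindered CH2 side.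
 - Br2 (CH2Cl2, −78 °C), then NaOMe/MeOH: anti addition of bromine followed by anti elimination of boron and bromide replaces boron by bromine with inversion of alkene geometry. The methoxide also cleaves the acetate, so the sequence comes back to the route at phenol 16.

3. Step 7. Facial selectivity in the hydrogenation of the methylidene may be insufficient, or 1,4-reduction followed by unselective enol protonation may intervene; either would give the C2 epimer. Fallback setting out from enone 10, keeping the pyran ring so that the cis ring fusion defines C2: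
 - H2, Pd/C should give the cis-fused saturated ketone F4.
 - Ethylene glycol, PPTS, benzene at reflux should give dioxolane F5.
 - Lithium 4,4'-di-tert-butylbiphenylide (THF, −78 °C) cleaves the aryl O–CH2 bond to a phenoxide and a primary alkyllithium. MeOH (1 equiv) protonates the alkyllithium to the methyl group, and Ac2O added to the same flask gives ketal acetate F6.
 - PPTS in wet acetone then releases the ketone and comes back to the route at 13.

## Further compounds

F1 | step 5 | racemic cis-fused 7,9b-dimethyl-3a,9b-dihydrocyclopenta[c]chromen-3(4H)-one (1:1 mixture of 10 and its enantiomer; the SMILES shows the (3aR,9bS) enantiomer that accompanies 10) | O=C1C=C[C@]2(C)c3ccc(C)cc3OC[C@H]12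
F2 | step 9 | 2-[(1R,2S)-1,2-dimethyl-3-methylidenecyclopentyl]-5-methylphenyl acetate | CC(=O)Oc1cc(C)ccc1[C@]1(C)CCC(=C)[C@@H]1C
F3 | step 9 | 2-[(1R,2S,3E)-3-(1,3,2-benzodioxaborol-2-ylmethylidene)-1,2-dimethylcyclopentyl]-5-methylphenyl acetate | CC(=O)Oc1cc(C)ccc1[C@]1(C)CC/C(=C\B2Oc3ccccc3O2)[C@@H]1C
F4 | step 7 | (3aS,9bR)-7,9b-dimethyl-1,2,3a,9b-tetrahydrocyclopenta[c]chromen-3(4H)-one | O=C1CC[C@@]2(C)c3ccc(C)cc3OC[C@@H]12
F5 | step 7 | (3aS,9bR)-7,9b-dimethyl-1,2,3a,9b-tetrahydro-4H-spiro[cyclopenta[c]chromene-3,2'-[1,3]dioxolane] | O1CCOC12CC[C@@]3(C)c4ccc(C)cc4OC[C@@H]23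
F6 | step 7 | 2-[(6R,7R)-6,7-dimethyl-1,4-dioxaspiro[4.4]nonan-7-yl]-5-methylphenyl acetate | CC(=O)Oc1cc(C)ccc1[C@]1(C)CCC2(OCCO2)[C@@H]1C
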